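**Strategy.** With 3,7-dioxabicyclo[3.3.0]octane numbering (C1 = C–OH bridgehead), everything rests on opening the oxolane ring C1–C5–C6–O7–C8 at O7–C6 and C5–H, which reveals an exocyclic styrene isomeric with the product. One cobalt-hydride radical-polar crossover cycloisomerisation adds the C8 hydroxyl across C5=C6, closing this last ring and setting C5 and C6. It exploits the para-oxygenated aryl on C6 (benzylic radical and cation stabilisation) and the cis-fusion demand of the two oxolane rings. The precursor, a monocyclic 2-aryl-4-arylidene-3-(hydroxymethyl)oxolan-3-ol, comes from Sharpless epoxidation of a symmetric bis(arylidene)butanediol with in situ epoxide opening.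

Key step: step 5

Numbering note: the labels C1–C8 and O3/O7 of the target are used for the corresponding atoms of every intermediate (C2 and C6 = ArCH, C4 and C8 = OCH2, C5 = CH bridgehead).

Remark on the chemistry: the Sharpless epoxidation of diol 6 is assumed to follow the usual facial rule, L-(+)-tartrate giving the (2S,3S)-oxirane from an (E)-2,3-disubstituted allylic alcohol.

Step 1
Reactants: 1 4-(benzyloxy)-3-methoxybenzaldehyde (2.2 equiv); 2 diethyl succinate
Product: 4 (2E,3E)-2,3-bis[4-(benzyloxy)-3-methoxybenzylidene]butanedioic acid, via Stobbe half-ester 3 (not isolated)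
Conditions: NaOEt (3 equiv), EtOH, reflux; then 2 M HCl
Reagents that add atoms: none
Why: Double Stobbe condensation, in which each aldolate lactonises onto the distal ester and opens by E1cB to an arylidene carboxylate, so that two condensations should give the diacid with each aryl group trans to its carboxyl group (E,E) for steric reasons.

Step 2
Reactants: 4 (2E,3E)-2,3-bis[4-(benzyloxy)-3-methoxybenzylidene]butanedioic acid
Product: 5 dimethyl (2E,3E)-2,3-bis[4-(benzyloxy)-3-methoxybenzylidene]butanedioate
Conditions: MeI, K2CO3, DMF, rt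
Reagents that add atoms: iodomethane, CI
Why: SN2 O-alkylation of the two carboxylates (alkylative esterification) under mild base, which should leave the benzyl ethers and the alkene geometry untouched.

Step 3
Reactants: 5 dimethyl (2E,3E)-2,3-bis[4-(benzyloxy)-3-methoxybenzylidene]butanedioate
Product: 6 (2E,3E)-2,3-bis[4-(benzyloxy)-3-methoxybenzylidene]butane-1,4-diol
Conditions: i-Bu2AlH (5 equiv), CH2Cl2, −78 to 0 °C; aq. potassium sodium tartrate
Reagents that add atoms: none
Why: 1,2-Hydride reduction of the two conjugated esters to the allylic alcohols, a reaction type that should not touch the trisubstituted alkenes or their geometry.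

Step 4
Reactants: 6 (2E,3E)-2,3-bis[4-(benzyloxy)-3-methoxybenzylidene]butane-1,4-diol
Product: 8 (2R,3S,4Z)-2-[4-(benzyloxy)-3-methoxyphenyl]-4-[4-(benzyloxy)-3-methoxybenzylidene]-3-(hydroxymethyl)oxolan-3-ol, via epoxy diol 7 (not isolated)
Conditions: Ti(OiPr)4 (1.1 equiv), L-(+)-diisopropyl tartrate (1.3 equiv), t-BuOOH (1.1 equiv, anhydrous), 4 Å MS, CH2Cl2, −25 to 0 °C
Reagents that add atoms: tert-butyl hydroperoxide, CC(C)(C)OO
Why: Sharpless asymmetric epoxidation of one of the two equivalent allylic alcohols should give the (2S,3S)-oxirane 7, whose titanium-activated p-alkoxybenzylic carbon is then opened with inversion by the other hydroxymethyl group (intramolecular epoxide opening to the five-membered ring), fixing C1 (S, C–O retained) and C2 (R, inverted).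

Step 5
Reactants: 8 (2R,3S,4Z)-2-[4-(benzyloxy)-3-methoxyphenyl]-4-[4-(benzyloxy)-3-methoxybenzylidene]-3-(hydroxymethyl)oxolan-3-ol
Product: 9 (1S,2R,5R,6S)-2,6-bis[4-(benzyloxy)-3-methoxyphenyl]-3,7-dioxabicyclo[3.3.0]octan-1-ol
Conditions: [N,N'-bis(3,5-di-tert-butylsalicylidene)cyclohexane-1,2-diaminato]cobalt, C36H52CoN2O2 (divalent cobalt, 5 mol %), 1-fluoro-2,4,6-trimethylpyridinium triflate (1.5 equiv), PhSiH3 (1.5 equiv), PhCF3, 0 °C to rt
Reagents that add atoms: none
Why: Metal-hydride hydrogen-atom-transfer (Mukaiyama-type) radical-polar crossover hydroalkoxylation: a cobalt hydride (trivalent cobalt), formed from the salen complex, the N-fluoropyridinium oxidant and PhSiH3, should deliver a hydrogen atom to C5 of the exocyclic styrene, and the resulting p-alkoxybenzylic radical at C6 is oxidised through an alkylcobalt species (tetravalent cobalt) to the benzylic cation, which the primary C8 hydroxyl captures. The closest known reaction is the cobalt-salen-catalysed intramolecular hydroalkoxylation of alkenols to cyclic ethers. The oxolane ring C1–C5–C6–O7–C8 closes by O7–C6 bond formation, a five-membered closure onto a free cation (formally 5-endo with respect to the original alkene, which does not hinder a stepwise cationic closure). C5 is controlled by the ring fusion, since only the isomer with the new C5–H cis to the C1 hydroxyl can close a cis-fused bicyclo[3.3.0] system and hydrogen delivery to the other face is expected to be returned by reverse transfer or loss of the C5 proton; C6 is controlled by closure with the aryl group on the convex (exo) face, which is also the more stable arrangement. The step needs Markovnikov regioselectivity (secured by the p-oxygenated aryl on C6), capture by the primary and not the tertiary hydroxyl (only the former gives a five-membered ring), and non-acidic conditions, because acid would dehydrate the tertiary allylic alcohol towards a furan.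

Step 6
Reactants: 9 (1S,2R,5R,6S)-2,6-bis[4-(benzyloxy)-3-methoxyphenyl]-3,7-dioxabicyclo[3.3.0]octan-1-ol
Product: 10 (1S,2R,5R,6S)-2,6-bis(4-hydroxy-3-methoxyphenyl)-3,7-dioxabicyclo[3.3.0]octan-1-ol (8-hydroxypinoresinol)
Conditions: H2 (1 atm), palladium on carbon (Pd/C, 10 wt%), EtOAc, rt, stopped at full debenzylation
Reagents that add atoms: none
Why: Hydrogenolysis of the two aryl benzyl ethers under neutral conditions should be much faster than cleavage of the cyclic benzylic C–O bonds and touches no stereocentre.

**Compound list**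

1 | 4-(benzyloxy)-3-methoxybenzaldehyde | COc1cc(C=O)ccc1OCc1ccccc1 | starting material
2 | diethyl succinate | CCOC(=O)CCC(=O)OCC | starting material
3 | (3E)-4-[4-(benzyloxy)-3-methoxyphenyl]-3-(ethoxycarbonyl)but-3-enoic acid (Stobbe half-ester, formed in the flask as its sodium salt) | CCOC(=O)/C(=C/c1ccc(OCc2ccccc2)c(OC)c1)CC(=O)O | intermediate
4 | (2E,3E)-2,3-bis[4-(benzyloxy)-3-methoxybenzylidene]butanedioic acid | COc1cc(/C=C(/C(=O)O)C(\C(=O)O)=C/c2ccc(OCc3ccccc3)c(OC)c2)ccc1OCc1ccccc1 | intermediate
5 | dimethyl (2E,3E)-2,3-bis[4-(benzyloxy)-3-methoxybenzylidene]butanedioate | COc1cc(/C=C(/C(=O)OC)C(\C(=O)OC)=C/c2ccc(OCc3ccccc3)c(OC)c2)ccc1OCc1ccccc1 | intermediate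
6 | (2E,3E)-2,3-bis[4-(benzyloxy)-3-methoxybenzylidene]butane-1,4-diol | COc1cc(/C=C(/CO)C(\CO)=C/c2ccc(OCc3ccccc3)c(OC)c2)ccc1OCc1ccccc1 | intermediate
7 | (2Z)-3-[4-(benzyloxy)-3-methoxyphenyl]-2-[(2S,3S)-3-[4-(benzyloxy)-3-methoxyphenyl]-2-(hydroxymethyl)oxiran-2-yl]prop-2-en-1-ol (formed in the flask) | OC[C@]1(/C(CO)=C\c2ccc(OCc3ccccc3)c(OC)c2)O[C@H]1c1ccc(OCc2ccccc2)c(OC)c1 | intermediate
8 | (2R,3S,4Z)-2-[4-(benzyloxy)-3-methoxyphenyl]-4-[4-(benzyloxy)-3-methoxybenzylidene]-3-(hydroxymethyl)oxolan-3-ol | COc1cc([C@H]2OC/C(=C/c3ccc(OCc4ccccc4)c(OC)c3)[C@]2(O)CO)ccc1OCc1ccccc1 | intermediate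
9 | (1S,2R,5R,6S)-2,6-bis[4-(benzyloxy)-3-methoxyphenyl]-3,7-dioxabicyclo[3.3.0]octan-1-ol | COc1cc([C@H]2OC[C@]3(O)[C@@H](c4ccc(OCc5ccccc5)c(OC)c4)OC[C@H]23)ccc1OCc1ccccc1 | intermediate
10 | (1S,2R,5R,6S)-2,6-bis(4-hydroxy-3-methoxyphenyl)-3,7-dioxabicyclo[3.3.0]octan-1-ol (8-hydroxypinoresinol) | COc1cc([C@H]2OC[C@]3(O)[C@@H](c4ccc(O)c(OC)c4)OC[C@H]23)ccc1O | target

**Step count and risks**

Total step count: 6. Longest linear sequence: 6 steps (from 1 and 2).

Steps most likely to fail:

Step 5 (key step). Hydrogen-atom transfer may occur with poor facial selectivity at C5 or at the wrong alkene carbon, or the benzylic cation may be intercepted by fluoride or the pyridine base before the hydroxyl closes the ring. The fallback sets out from 8 and replaces the one-step cycloisomerisation by a cyclofunctionalisation and reduction pair. Treatment with PhSeCl and 2,6-lutidine in CH2Cl2 at −78 °C should form the seleniranium ion on the C5 face opposite to C8, so that O7 attacks C6 in an anti 5-endo-trig selenoetherification and gives the selenide (1S,2R,5S,6R)-2,6-bis[4-(benzyloxy)-3-methoxyphenyl]-5-(phenylselanyl)-3,7-dioxabicyclo[3.3.0]octan-1-ol F1. Only this face can cyclise, and anti addition to the (Z)-alkene places the aryl group exo. Radical deselenation with Bu3SnH and AIBN in toluene at 90 °C then gives a bridgehead radical that can only accept hydrogen to form the cis-fused system, and the route is rejoined at 9.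

Step 4. The second allylic hydroxyl may bind titanium and erode the enantioselectivity or lead to double epoxidation, and the labile p-alkoxyaryl epoxide may be opened by external nucleophiles instead of the internal hydroxyl. The fallback sets out from 6. Monosilylation (NaH, 1 equiv, then TBSCl, THF) should give (2E,3E)-2,3-bis[4-(benzyloxy)-3-methoxybenzylidene]-4-[(tert-butyldimethylsilyl)oxy]butan-1-ol F2, in which a single free allylic alcohol directs the Sharpless epoxidation (Ti(OiPr)4, L-(+)-diisopropyl tartrate, t-BuOOH, −25 °C). This gives the epoxy alcohol [(2S,3S)-3-[4-(benzyloxy)-3-methoxyphenyl]-2-[(1Z)-1-[4-(benzyloxy)-3-methoxyphenyl]-3-[(tert-butyldimethylsilyl)oxy]prop-1-en-2-yl]oxiran-2-yl]methanol F3, which is carried on crude. Desilylation with tetrabutylammonium fluoride in THF at 0 °C frees the hydroxyl, which should open the epoxide (if needed with pyridinium p-toluenesulfonate), and the route is rejoined at 8.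

Step 1. The second condensation may stall at the half-ester carboxylate 3, whose remaining methylene is only weakly acidic, so that little diacid forms. The fallback sets out from 1 and 2 and runs the two condensations separately. The half-ester 3 is made and isolated (t-BuOK, t-BuOH), then methylated (MeI, K2CO3, DMF) to 1-ethyl 4-methyl (2E)-2-[4-(benzyloxy)-3-methoxybenzylidene]butanedioate F4, whose methylene is now alpha to an ester. A second Stobbe condensation with 1 (t-BuOK, t-BuOH) should give (2E,3E)-2,3-bis[4-(benzyloxy)-3-methoxybenzylidene]-4-methoxy-4-oxobutanoic acid F5, and saponification (NaOH, aqueous EtOH, then HCl) rejoins the route at 4.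

Further compounds
F1 | step 5 | (1S,2R,5S,6R)-2,6-bis[4-(benzyloxy)-3-methoxyphenyl]-5-(phenylselanyl)-3,7-dioxabicyclo[3.3.0]octan-1-ol | COc1cc([C@H]2OC[C@]3(O)[C@@H](c4ccc(OCc5ccccc5)c(OC)c4)OC[C@]23[Se]c2ccccc2)ccc1OCc1ccccc1
F2 | step 4 | (2E,3E)-2,3-bis[4-(benzyloxy)-3-methoxybenzylidene]-4-[(tert-butyldimethylsilyl)oxy]butan-1-ol | COc1cc(/C=C(/CO)C(\CO[Si](C)(C)C(C)(C)C)=C/c2ccc(OCc3ccccc3)c(OC)c2)ccc1OCc1ccccc1
F3 | step 4 | [(2S,3S)-3-[4-(benzyloxy)-3-methoxyphenyl]-2-[(1Z)-1-[4-(benzyloxy)-3-methoxyphenyl]-3-[(tert-butyldimethylsilyl)oxy]prop-1-en-2-yl]oxiran-2-yl]methanol | OC[C@]1(/C(CO[Si](C)(C)C(C)(C)C)=C\c2ccc(OCc3ccccc3)c(OC)c2)O[C@H]1c1ccc(OCc2ccccc2)c(OC)c1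
F4 | step 1 | 1-ethyl 4-methyl (2E)-2-[4-(benzyloxy)-3-methoxybenzylidene]butanedioate | CCOC(=O)/C(=C/c1ccc(OCc2ccccc2)c(OC)c1)CC(=O)OC
F5 | step 1 | (2E,3E)-2,3-bis[4-(benzyloxy)-3-methoxybenzylidene]-4-methoxy-4-oxobutanoic acid | COc1cc(/C=C(/C(=O)O)C(\C(=O)OC)=C/c2ccc(OCc3ccccc3)c(OC)c2)ccc1OCc1ccccc1
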